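**Plan**
1. Cuts: (a) the veratryl–carbinol carbon bond, made from an aryl Grignard reagent and an oxolane-2-carbaldehyde, with the carbinol configuration then set through the ketone. (b) The anisyl–C3 bond, made as an sp2–sp2 coupling once the oxolane is raised in oxidation level (C5H2 to a lactone C=O, C3–C4 to an enol C=C).
2. Enabling feature: oxolane atoms C5, C4(OH), C3(aryl), C2 and O1 plus the carbinol carbon are the C1 lactone carbonyl, C2 enol carbon, C3 vinylogous-acid carbon, C4, ring O and C5 of L-ascorbic acid. The aryl-bearing C3 is the carbon whose acidic OH can become a triflate. The all-cis C2/C3/C4 pattern is the L-gulo pattern that syn hydrogenation of that furanone ring gives.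
3. Forward order: the furanone ring of 1 is kept throughout and becomes the oxolane. The sequence is O2 benzylation, O3 triflation, arylation at C3, hydrogenation, lactone C=O to CH2, excision of C6, veratryl addition, oxidation/reduction, desilylation.
4. Stereochemistry: only C4 of ascorbic acid (oxolane C2) is imported. It sends hydrogen to the opposite ring face, which sets oxolane C3 and C4. Together with ring O1 it steers a chelation-controlled ketone reduction, which sets the carbinol carbon.

Key step: step 3

Remark on numbering: sugar numbering (C1 = lactone carbonyl to C6) is used for 1–11. It maps onto the target as C1 = oxolane C5, C2 = oxolane C4, C3 = oxolane C3, C4 = oxolane C2, C5 = carbinol carbon.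
Remark on supply: 1 (the acetonide of L-ascorbic acid), 4 and 13 (as a THF solution) are assumed to be purchasable.

**Step 1**
Reactants: 1 5,6-O-isopropylidene-L-ascorbic acid
Product: 2 2-O-benzyl-5,6-O-isopropylidene-L-ascorbic acid
Conditions: t-BuOK (2.0 equiv), DMSO/THF, 0 °C; BnBr (1.0 equiv), rt; 1 M HCl work-up
Reagents that add atoms: benzyl bromide, BrCc1ccccc1
Why: Williamson O-alkylation of the ascorbate dianion: the O3 charge is delocalised into the lactone carbonyl (vinylogous carboxylate) whereas the O2 alkoxide is localised and the better nucleophile, so one equivalent of BnBr should be taken up at O2, and no stereocentre is touched.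

**Step 2**
Reactants: 2 2-O-benzyl-5,6-O-isopropylidene-L-ascorbic acid
Product: 3 2-O-benzyl-5,6-O-isopropylidene-3-O-(trifluoromethylsulfonyl)-L-ascorbic acid
Conditions: Tf2O (1.1 equiv), pyridine (1.5 equiv), CH2Cl2, −78 to 0 °C
Reagents that add atoms: trifluoromethanesulfonic anhydride, O=S(=O)(OS(=O)(=O)C(F)(F)F)C(F)(F)F
Why: O-sulfonylation (enol triflate formation) of the one remaining acidic OH makes C3 an sp2 electrophile, and the weak base at low temperature leaves the γ-H at C4 alone.

**Step 3**
Reactants: 3 2-O-benzyl-5,6-O-isopropylidene-3-O-(trifluoromethylsulfonyl)-L-ascorbic acid; 4 4-methoxyphenylboronic acid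
Product: 5 (5S)-3-(benzyloxy)-5-[(4S)-2,2-dimethyl-1,3-dioxolan-4-yl]-4-(4-methoxyphenyl)furan-2(5H)-one
Conditions: Pd(PPh3)4 (5 mol %), K3PO4 (1.5 equiv), 1,4-dioxane, 60 °C
Reagents that add atoms: none
Why: Suzuki–Miyaura coupling: zerovalent palladium inserts into the C3–OTf bond, which is activated as the β-position of the 2(5H)-furanone (a vinylogous acyl triflate), the phosphate-activated boronate hands the anisyl group to divalent palladium, and reductive elimination forms the aryl–C3 bond. The closest known reaction type is the coupling of 4-triflyloxy- and 4-tosyloxy-2(5H)-furanones (tetronic acid sulfonates) with arylboronic acids. No ring is closed and no stereocentre is formed here; the step creates the flat, tetrasubstituted C2=C3 unit carrying oxygen at C2 and anisyl at C3, so that both remaining ring stereocentres can be set by one syn addition of hydrogen in step 4 under the control of C4. Chemoselectivity is inherent, because the triflate is the only bond that zerovalent palladium can enter (benzyl enol ether, lactone and acetonide are inert). The selectivity that must be secured is retention at C4, whose H is the γ-H of the butenolide: a sparingly soluble base in an aprotic solvent at moderate temperature should avoid the dienolate, which would racemise C4 or expel O5 of the acetonide.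

**Step 4**
Reactants: 5 (5S)-3-(benzyloxy)-5-[(4S)-2,2-dimethyl-1,3-dioxolan-4-yl]-4-(4-methoxyphenyl)furan-2(5H)-one
Product: 7 3-deoxy-5,6-O-isopropylidene-3-C-(4-methoxyphenyl)-L-gulono-1,4-lactone (all-cis; 3S,4R,5S as an oxolan-2-one), via free enol lactone 6 (not isolated)
Conditions: H2 (4 atm), 10% Pd/C, EtOAc, rt
Reagents that add atoms: none
Why: Heterogeneous catalytic hydrogenation (benzyl enol ether hydrogenolysis, then syn addition of H2 to the 3-hydroxy-2(5H)-furanone C=C): as in the known conversion of L-ascorbic acid into L-gulono-1,4-lactone, the ring should bind to the metal by the face opposite to the C4 dioxolanyl group, so both H atoms arrive trans to it and C2-OH, C3-anisyl and the C4 side chain end up all-cis.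

**Step 5**
Reactants: 7 3-deoxy-5,6-O-isopropylidene-3-C-(4-methoxyphenyl)-L-gulono-1,4-lactone
Product: 8 2-O-(tert-butyldimethylsilyl)-3-deoxy-5,6-O-isopropylidene-3-C-(4-methoxyphenyl)-L-gulono-1,4-lactone
Conditions: TBSOTf (1.2 equiv), 2,6-lutidine (1.5 equiv), CH2Cl2, 0 °C
Reagents that add atoms: tert-butyldimethylsilyl trifluoromethanesulfonate, CC(C)(C)[Si](C)(C)OS(=O)(=O)C(F)(F)F
Why: Silyl ether formation with the reactive silyl triflate copes with the hindered OH beside the cis anisyl group without a base strong enough to epimerise C2; the group later blocks hydroxyl-delivered hydride in step 11 and leaves with fluoride instead of acid.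

**Step 6**
Reactants: 8 2-O-(tert-butyldimethylsilyl)-3-deoxy-5,6-O-isopropylidene-3-C-(4-methoxyphenyl)-L-gulono-1,4-lactone
Product: 9 2-O-(tert-butyldimethylsilyl)-3-deoxy-5,6-O-isopropylidene-3-C-(4-methoxyphenyl)-L-gulofuranose (lactol; anomeric mixture)
Conditions: i-Bu2AlH (1.1 equiv), CH2Cl2, −78 °C; aqueous work-up
Reagents that add atoms: none
Why: Partial lactone reduction: the tetrahedral aluminium hemiacetal is stable at −78 °C and gives the lactol on work-up, while silyl ether and acetonide are inert to the hydride.

**Step 7**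
Reactants: 9 lactol (anomeric mixture)
Product: 10 (2S,3S,4S)-4-(tert-butyldimethylsilyloxy)-2-[(4S)-2,2-dimethyl-1,3-dioxolan-4-yl]-3-(4-methoxyphenyl)oxolane (all-cis)
Conditions: Et3SiH (3 equiv), BF3·OEt2 (1.2 equiv), CH2Cl2, −78 to −20 °C
Reagents that add atoms: none
Why: Ionic reduction of a lactol (silane/Lewis acid deoxygenation through the ring oxocarbenium ion) turns C1 into the ring CH2; it is placed here because no ionisable benzylic C–O bond is present yet.

**Step 8**
Reactants: 10 all-cis oxolane acetonide
Product: 12 (2S,3S,4S)-4-(tert-butyldimethylsilyloxy)-3-(4-methoxyphenyl)oxolane-2-carbaldehyde, via free diol 11 (not isolated)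
Conditions: H5IO6 (1.5 equiv), EtOAc, 0 °C to rt
Reagents that add atoms: none
Why: Periodic acid first hydrolyses the terminal acetonide and then performs the Malaprade glycol cleavage in the same flask, excising C6; the configurationally labile cis aldehyde is taken on crude.

**Step 9**
Reactants: 12 (2S,3S,4S)-4-(tert-butyldimethylsilyloxy)-3-(4-methoxyphenyl)oxolane-2-carbaldehyde; 13 3,4-dimethoxyphenylmagnesium bromide
Product: 14 (3,4-dimethoxyphenyl)[(2S,3S,4S)-4-(tert-butyldimethylsilyloxy)-3-(4-methoxyphenyl)oxolan-2-yl]methanol (both carbinol epimers)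
Conditions: 13 (1.5 equiv), THF, −78 °C; water quench
Reagents that add atoms: none
Why: Grignard 1,2-addition of an aryl nucleophile should outrun enolisation at −78 °C, and the configuration of the new carbinol carbon does not matter because step 10 erases it.

**Step 10**
Reactants: 14 carbinol (both epimers)
Product: 15 (3,4-dimethoxyphenyl)[(2S,3S,4S)-4-(tert-butyldimethylsilyloxy)-3-(4-methoxyphenyl)oxolan-2-yl]methanone
Conditions: Dess–Martin periodinane (1.2 equiv), CH2Cl2, 0 °C to rt
Reagents that add atoms: none
Why: Dess–Martin oxidation runs under near-neutral conditions, so the α-alkoxy ketone should keep its cis configuration at oxolane C2, and silyl ether and arenes are untouched.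

**Step 11**
Reactants: 15 aryl ketone
Product: 16 (R)-(3,4-dimethoxyphenyl)[(2S,3S,4S)-4-(tert-butyldimethylsilyloxy)-3-(4-methoxyphenyl)oxolan-2-yl]methanol
Conditions: Zn(BH4)2 (ether solution), Et2O, −20 to 0 °C; aqueous work-up
Reagents that add atoms: none
Why: Cram-chelate-controlled reduction of an α-alkoxy ketone: zinc ties ring O1 and the carbonyl O into a five-membered chelate and hydride enters from the side of the C2–H, away from C3 with its anisyl group and the neighbouring silyl ether, which gives the anti (erythro) O1/OH pair, i.e. the (R)-carbinol.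

**Step 12**
Reactants: 16 silyl-protected (R)-carbinol
Product: 17 (3S,4R,5S)-5-[(R)-(3,4-dimethoxyphenyl)(hydroxy)methyl]-4-(4-methoxyphenyl)oxolan-3-ol (target)
Conditions: n-Bu4NF (1.2 equiv), THF, 0 °C to rt
Reagents that add atoms: none
Why: Fluoride-driven desilylation (formation of the strong Si–F bond) is acid-free, so the ionisable veratryl carbinol should keep its configuration.

**Compound list**
1 | 5,6-O-isopropylidene-L-ascorbic acid | CC1(C)OC[C@H](O1)[C@H]2OC(=O)C(O)=C2O | starting material
2 | 2-O-benzyl-5,6-O-isopropylidene-L-ascorbic acid | CC1(C)OC[C@H](O1)[C@H]2OC(=O)C(OCc3ccccc3)=C2O | intermediate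
3 | 2-O-benzyl-5,6-O-isopropylidene-3-O-(trifluoromethylsulfonyl)-L-ascorbic acid | CC1(C)OC[C@H](O1)[C@H]2OC(=O)C(OCc3ccccc3)=C2OS(=O)(=O)C(F)(F)F | intermediate
4 | 4-methoxyphenylboronic acid | COc1ccc(B(O)O)cc1 | starting material
5 | (5S)-3-(benzyloxy)-5-[(4S)-2,2-dimethyl-1,3-dioxolan-4-yl]-4-(4-methoxyphenyl)furan-2(5H)-one | CC1(C)OC[C@H](O1)[C@H]2OC(=O)C(OCc3ccccc3)=C2c4ccc(OC)cc4 | intermediate
6 | (5S)-5-[(4S)-2,2-dimethyl-1,3-dioxolan-4-yl]-3-hydroxy-4-(4-methoxyphenyl)furan-2(5H)-one (free enol lactone) | CC1(C)OC[C@H](O1)[C@H]2OC(=O)C(O)=C2c3ccc(OC)cc3 | intermediate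
7 | 3-deoxy-5,6-O-isopropylidene-3-C-(4-methoxyphenyl)-L-gulono-1,4-lactone (all-cis) | COc1ccc([C@H]2[C@@H]([C@@H]3COC(C)(C)O3)OC(=O)[C@H]2O)cc1 | intermediate
8 | 2-O-TBS ether of 7 | COc1ccc([C@H]2[C@@H]([C@@H]3COC(C)(C)O3)OC(=O)[C@H]2O[Si](C)(C)C(C)(C)C)cc1 | intermediate
9 | lactol from 8 (anomeric mixture) | COc1ccc([C@H]2[C@@H]([C@@H]3COC(C)(C)O3)OC(O)[C@H]2O[Si](C)(C)C(C)(C)C)cc1 | intermediate
10 | (2S,3S,4S)-4-(tert-butyldimethylsilyloxy)-2-[(4S)-2,2-dimethyl-1,3-dioxolan-4-yl]-3-(4-methoxyphenyl)oxolane | COc1ccc([C@H]2[C@@H]([C@@H]3COC(C)(C)O3)OC[C@H]2O[Si](C)(C)C(C)(C)C)cc1 | intermediate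
11 | (1S)-1-[(2S,3S,4S)-4-(tert-butyldimethylsilyloxy)-3-(4-methoxyphenyl)oxolan-2-yl]ethane-1,2-diol (free diol) | COc1ccc([C@H]2[C@@H]([C@@H](O)CO)OC[C@H]2O[Si](C)(C)C(C)(C)C)cc1 | intermediate
12 | (2S,3S,4S)-4-(tert-butyldimethylsilyloxy)-3-(4-methoxyphenyl)oxolane-2-carbaldehyde | COc1ccc([C@H]2[C@@H](C=O)OC[C@H]2O[Si](C)(C)C(C)(C)C)cc1 | intermediate
13 | 3,4-dimethoxyphenylmagnesium bromide | COc1ccc([Mg]Br)cc1OC | starting material
14 | (3,4-dimethoxyphenyl)[(2S,3S,4S)-4-(tert-butyldimethylsilyloxy)-3-(4-methoxyphenyl)oxolan-2-yl]methanol, both carbinol epimers | COc1ccc([C@H]2[C@@H](C(O)c3ccc(OC)c(OC)c3)OC[C@H]2O[Si](C)(C)C(C)(C)C)cc1 | intermediate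
15 | (3,4-dimethoxyphenyl)[(2S,3S,4S)-4-(tert-butyldimethylsilyloxy)-3-(4-methoxyphenyl)oxolan-2-yl]methanone | COc1ccc([C@H]2[C@@H](C(=O)c3ccc(OC)c(OC)c3)OC[C@H]2O[Si](C)(C)C(C)(C)C)cc1 | intermediate
16 | (R)-(3,4-dimethoxyphenyl)[(2S,3S,4S)-4-(tert-butyldimethylsilyloxy)-3-(4-methoxyphenyl)oxolan-2-yl]methanol | COc1ccc([C@H]2[C@@H]([C@H](O)c3ccc(OC)c(OC)c3)OC[C@H]2O[Si](C)(C)C(C)(C)C)cc1 | intermediate
17 | (3S,4R,5S)-5-[(R)-(3,4-dimethoxyphenyl)(hydroxy)methyl]-4-(4-methoxyphenyl)oxolan-3-ol | COc1ccc([C@H]2[C@@H]([C@H](O)c3ccc(OC)c(OC)c3)OC[C@H]2O)cc1 | target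

**Step count**
Total step count: 12. Longest linear sequence: 12 steps (from 1).

**Steps most likely to fail**

Step 4. After the fast loss of benzyl, the stabilised free enol may take up hydrogen only sluggishly at its tetrasubstituted double bond. It may also tautomerise to the 2-oxo lactone, which would erode C3, or suffer hydrogenolysis of the allylic C4–O bond on prolonged exposure.
The fallback sets out from 5 and comes back at 8.
- Compound 5 is only debenzylated (10% Pd/C, H2 at 1 atm, EtOAc, stopped after one equivalent), and the enol lactone 6 is this time isolated.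
- Its O2 is capped with TBSOTf and 2,6-lutidine to give (5S)-3-(tert-butyldimethylsilyloxy)-5-[(4S)-2,2-dimethyl-1,3-dioxolan-4-yl]-4-(4-methoxyphenyl)furan-2(5H)-one F1.
- F1 is a fixed silyl enol ether that cannot tautomerise and carries no group to be lost. It can therefore be forced under pressure (10% Pd/C, H2 at 50 atm, EtOAc).
- Hydrogen should again enter opposite to the dioxolanyl group, which delivers 8 directly.

Step 3. The base may cleave the S–O bond of the vinylogous acyl triflate and return 2. It may also deprotonate the γ-position, with loss of configuration at C4.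
The fallback sets out from 3 and comes back at 5, and uses neither palladium nor base.
- Commercial 4-methoxyphenylmagnesium bromide (2 equiv) and CuI (1 equiv) in THF at −40 °C give bromomagnesium bis(4-methoxyphenyl)cuprate F2.
- F2 replaces the triflate of 3 at −78 °C by the known organocopper substitution of enol triflates. At a β-sulfonyloxy enoate this runs as addition–elimination, and it forms the same aryl–C3 bond.

Step 11. Incomplete chelation may give poor facial selectivity. Enolisation of the ketone during steps 10 and 11 may epimerise oxolane C2 to the more stable trans series.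
The fallback sets out from 12, comes back at 16, and avoids the ketone altogether.
- Grignard reagent 13 is transmetalated with ClTi(OiPr)3 (THF, −78 to 0 °C) to (3,4-dimethoxyphenyl)titanium triisopropoxide F3.
- F3 is weakly basic and non-chelating. It should add to aldehyde 12 under Felkin–Anh control: the C2–O1 bond lies perpendicular to the carbonyl group and the nucleophile passes the C2–H.
- This gives the anti (R)-carbinol 16 in the bond-forming step itself.

**Further compounds**
F1 | step 4 | (5S)-3-(tert-butyldimethylsilyloxy)-5-[(4S)-2,2-dimethyl-1,3-dioxolan-4-yl]-4-(4-methoxyphenyl)furan-2(5H)-one | CC1(C)OC[C@H](O1)[C@H]2OC(=O)C(O[Si](C)(C)C(C)(C)C)=C2c3ccc(OC)cc3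
F2 | step 3 | bromomagnesium bis(4-methoxyphenyl)cuprate | COc1ccc([Cu-]c2ccc(OC)cc2)cc1.[Mg+]Br
F3 | step 11 | (3,4-dimethoxyphenyl)titanium triisopropoxide | COc1ccc([Ti](OC(C)C)(OC(C)C)OC(C)C)cc1OC
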